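**Late readings.** At 34 min the east run has lost 19.0 mM of starting material on a reagent charge of 10.0 mM, which is more. So, on this reading, about 9.01 mM or more left by a way that takes no reagent. By 18 min the east run has lost 16.8 mM, but part of that took no reagent, so catalysed reaction may still be running, and the slope between its last two readings is an estimate of that loss, too high if it is. The tail constant, the fall in the logarithm of starting material per minute between them, reads 0.0737 /min. I treat it as a first-order constant and carry it into the other flasks.

| flask | starting material | reagent | free catalyst | time |
|---|---|---|---|---|
| north | 50.0 mM | 40.0 mM | 2.50 mM |  |
| east | 20.0 mM | 10.0 mM | 2.50 mM |  |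
| south-west | 50.0 mM | 40.0 mM | 7.50 mM |  |
| north-west | 100 mM | 40.0 mM | 2.50 mM |  |
| north-east | 50.0 mM | 16.0 mM | 2.50 mM | 34 min |

| north run: time / min | north run: [starting material] / mM | east run: time / min | east run: [starting material] / mM | south-west run: time / min | south-west run: [starting material] / mM | north-west run: time / min | north-west run: [starting material] / mM |
|---|---|---|---|---|---|---|---|
| 1.4 | 43.14 | 1.4 | 17.70 | 1.4 | 40.05 | 1.4 | 88.31 |
| 2.6 | 38.60 | 2.6 | 15.69 | 2.6 | 32.79 | 2.6 | 80.54 |
| 4.9 | 30.84 | 4.9 | 12.67 | 4.9 | 22.78 | 4.9 | 66.33 |
| 9.4 | 19.21 | 9.4 | 7.84 | 9.4 | 10.27 | 9.4 | 45.19 |
| 18 | 6.98 | 18 | 3.22 | 18 | 2.02 | 18 | 19.47 |
| 34 | 0.66 | 34 | 0.99 | 34 | 0 | 34 | 2.66 |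

(standard deviation of a reading: 0.2 mM)

- the exponent of [starting material] in the starting rate at the charge of the north run (at the point where two percent of the starting material have become product) (one fixed amount of product, the same in the runs compared)
- the exponent of [free catalyst] in the starting rate at the charge of the north run (at the point where two percent of the starting material have become product)
- starting material in the north-east run at 34 min, as a share of the starting material charged

- Overall: starting material + reagent -> product, with free catalyst as catalyst.
- Constant volume, constant temperature.
- A reading of a species includes what of it is bound.
- "The second partner" is reagent.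
- An order is taken over about fifteen percent of the charge, up and down.

**Net rate.** From the fall over the first interval I subtract the tail constant times the mean amount present. The north run keeps 1.47 mM/min. Each such rate carries a scatter near 0.143 mM/min.

**More catalyst.** By hand, tripling the catalyst should triple a net rate that is first order in it. The south-west run gives 3.79 mM/min, so my order over that tripling is 0.863.

**More substrate.** By hand, doubling the starting material should double the rate if the catalyst waits for it. The north-west run gives 1.41 mM/min, an order of −0.0579 over that doubling. I read this as small, not exactly zero.

**Less reagent.** In the north-east run, reagent is the limiting reagent. On the first round I let the tail constant act alone, which leaves 8.16% of the charge at 34 min. On the next round the catalyst removes 16.0 mM at the north net rate, and I place that removal on average at 5.45 min. What it took would otherwise have decayed until 34 min, so my share falls to 4.26%.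

**The forecast.** It gives 0.8 for starting material, 0.5 for catalyst and 2.8% for the share. Its ground is this: “Reagent therefore barely limits the rate, and the decay continues after its nominal exhaustion.” My reckoning differs: a lower order in starting material, a higher one in catalyst, and a larger share.

**The flask.** The orders come to 0.31 in starting material and 0.77 in catalyst, and the north-east share is 6.77%.

    free catalyst + starting material → catalyst-substrate complex (85.20 /M/min)
    catalyst-substrate complex + reagent → loaded catalyst (87.60 /M/min)
    loaded catalyst → product + free catalyst (0.9240 /min)
    2 free catalyst ⇌ resting dimer, settled at all times (533.0 /M)
    starting material → decomposed substrate (0.06240 /min)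

**Lost substrate.** The north-east share is this low because of the path to decomposed substrate. With that path taken away, the same flask keeps 68.2% at 34 min instead of 6.77%, a gap of 61 percentage points. That kept share matches what the reagent charge leaves of the starting material, 68.0%. Carried over the 34 min of the north-east run, the tail constant of 0.0737 /min by itself leaves 8.16% of the charge, and the flask holds 6.77%.

(The data are calculated for substances that don't exist, and the scatter is random.)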